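Assumption: in the O-aryl oxiranium formed in the key step, C–O heterolysis follows benzylic cation stability, so the ring B triflates direct cleavage to C3. Locants follow 2,3-dihydro-1-benzofuran numbering; ring A is the benzo ring, ring B the aryl on C2, ring C the aryl on C3, ring D the guaiacyl ring.

**Retrosynthetic overview**
1. End game: the C6 styryl arm (ring D) comes from Horner–Wadsworth–Emmons olefination of a C6 aldehyde (from a C6 ester); the phenols are unmasked last (four benzyl ethers, two ring B triflates).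
2. Key disconnection: C3–C3a together with O1–C7a, by formal insertion of a ring A aryne (C3a≡C7a) into the C3–O bond of an enantiopure trans-oxirane whose oxygen becomes O1; the oxirane is a temporary strained ring, and the dihydrofuran ring closes when C3a bonds to C3.
3. Enabling feature: C3a lies between C7a (O1) and the oxygen-bearing C4, so the aryne is a 3-alkoxyaryne that takes the oxygen at C7a and puts the carbanion on C3a; ring B has its oxygens ortho and para to C2, where triflates switch off ionisation at C2 so that only the C3–O bond opens.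
4. The oxirane comes from the E-stilbene (Shi epoxidation sets C2 and C3), the stilbene from olefination of two bought arenes; the aryne precursor comes from methyl 4-bromo-3,5-dihydroxybenzoate by retro-Brook silylation and triflation.
5. Ring order: oxirane (temporary), then the dihydrofuran ring (key step); all four benzene rings are bought.

Key step: step 7

**Route**

Step 1
Reactants: 1 2,4-dihydroxybenzaldehyde
Product: 2 4-formyl-1,3-phenylene bis(trifluoromethanesulfonate)
Conditions: Tf2O (2.3 equiv), pyridine, CH2Cl2, 0 °C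
Reagents that add atoms: trifluoromethanesulfonic anhydride, O=S(=O)(OS(=O)(=O)C(F)(F)F)C(F)(F)F
Why: O-sulfonylation of both phenols should give the bis-triflate, which carries the ring B oxygens as strongly electron-withdrawing, base-removable groups.

Step 2
Reactants: 3 3,5-bis(benzyloxy)benzyl bromide
Product: 4 diethyl [3,5-bis(benzyloxy)benzyl]phosphonate
Conditions: P(OEt)3 (3 equiv, neat), 130 °C
Reagents that add atoms: triethyl phosphite, CCOP(OCC)OCC
Why: Michaelis–Arbuzov reaction of a primary benzylic bromide should proceed cleanly, with bromoethane distilling off.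

Step 3
Reactants: 2 4-formyl-1,3-phenylene bis(trifluoromethanesulfonate); 4 diethyl [3,5-bis(benzyloxy)benzyl]phosphonate
Product: 5 4-{(E)-2-[3,5-bis(benzyloxy)phenyl]ethenyl}-1,3-phenylene bis(trifluoromethanesulfonate)
Conditions: NaH, THF, 0 °C (anion of 4 preformed), then 2, 0 °C to rt
Reagents that add atoms: none
Why: Horner–Wadsworth–Emmons olefination of the electron-poor aldehyde with a benzylic phosphonate anion should give the E-stilbene, and a preformed, non-alkoxide base spares the aryl triflates.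

Step 4
Reactants: 5 4-{(E)-2-[3,5-bis(benzyloxy)phenyl]ethenyl}-1,3-phenylene bis(trifluoromethanesulfonate)
Product: 6 4-{(2R,3R)-3-[3,5-bis(benzyloxy)phenyl]oxiran-2-yl}-1,3-phenylene bis(trifluoromethanesulfonate)
Conditions: D-fructose-derived Shi ketone (30 mol%), Oxone (2KHSO5·KHSO4·K2SO4), K2CO3, n-Bu4NHSO4, MeCN/dimethoxymethane/aq. buffer pH 10.5, 0 °C
Reagents that add atoms: potassium peroxymonosulfate (active part of Oxone), [K+].[O-]S(=O)(=O)OO
Why: Shi asymmetric epoxidation of a trans-1,2-diarylethene should deliver oxygen through the spiro transition state of the chiral dioxirane to give the (2R,3R)-trans-oxirane, which sets both future stereocenters; the triflates also make this otherwise acid-labile stilbene oxide stable to isolation.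

Step 5
Reactants: 7 methyl 4-bromo-3,5-dihydroxybenzoate
Product: 8 methyl 3-(benzyloxy)-4-bromo-5-hydroxybenzoate
Conditions: BnBr (1.0 equiv), K2CO3, DMF, rt; separation from bis-ether and recovered 7
Reagents that add atoms: benzyl bromide, BrCc1ccccc1
Why: Williamson mono-etherification of a C2v-symmetric diol should give a single mono-ether, since both hydroxyls are equivalent.

Step 6
Reactants: 8 methyl 3-(benzyloxy)-4-bromo-5-hydroxybenzoate
Product: 11 methyl 3-(benzyloxy)-4-(trimethylsilyl)-5-{[(trifluoromethyl)sulfonyl]oxy}benzoate, via aryl trimethylsilyl ether 9 (not isolated), via lithium 2-silylphenolate 10 (not isolated)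
Conditions: (Me3Si)2NH, THF, 65 °C, evaporate; n-BuLi, THF, −100 to −78 °C; PhNTf2, −78 °C to rt
Reagents that add atoms: hexamethyldisilazane, C[Si](C)(C)N[Si](C)(C)C; N-phenyl-bis(trifluoromethanesulfonimide), O=S(=O)(N(c1ccccc1)S(=O)(=O)C(F)(F)F)C(F)(F)F
Why: O-silylation, bromine–lithium exchange and 1,3-retro-Brook O-to-C silyl migration (fast at the aryllithium flanked by two oxygens), then triflation of the phenolate, is the standard entry to 2-silylaryl triflates and places silicon on the future C3a.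

Step 7
Reactants: 6 4-{(2R,3R)-3-[3,5-bis(benzyloxy)phenyl]oxiran-2-yl}-1,3-phenylene bis(trifluoromethanesulfonate); 11 methyl 3-(benzyloxy)-4-(trimethylsilyl)-5-{[(trifluoromethyl)sulfonyl]oxy}benzoate
Product: 14 methyl (2S,3S)-4-(benzyloxy)-3-[3,5-bis(benzyloxy)phenyl]-2-{2,4-bis[(trifluoromethanesulfonyl)oxy]phenyl}-2,3-dihydro-1-benzofuran-6-carboxylate, via 3-alkoxyaryne 12 (not isolated), via O-aryl oxiranium zwitterion 13 (not isolated)
Conditions: CsF (4 equiv), 18-crown-6, toluene, 40 °C; 11 (2.5 equiv) added slowly to 6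
Reagents that add atoms: none
Why: Fluoride removes the silyl group of 11 and expels triflate to give aryne 12, whose C7a terminus (remote from the C4 benzyloxy group) is attacked by the oxirane oxygen of 6, leaving the carbanion on C3a in zwitterion 13; strain release then breaks the C3–O bond of the three-membered ring and the C3a carbanion bonds to C3. The closest known reaction type is the formal insertion of arynes into the benzylic C–O bond of aryl oxiranes, which gives 3-aryl-2,3-dihydrobenzofurans. The five-membered ring is closed by intramolecular anion–cation recombination, a unimolecular front-side substitution at C3 in which the leaving oxygen stays in the ring as O1, so no concerted backside displacement is involved. C2 keeps the configuration set in step 4 because its C–O bond is never broken, and C3 should form with retention because C3a bonds on the face just vacated by oxygen within the tight ion pair, the trans product also being the more stable one. Two selectivities are needed: the regiochemistry on the aryne, secured by the C4 benzyloxy group of ring A (aryne distortion and inductive stabilisation of the C3a carbanion), and cleavage of C3–O and not C2–O, secured by the two triflates on ring B, which make positive charge at C2 untenable while the 3,5-bis(benzyloxy)phenyl group on C3 behaves like a plain phenyl group.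

Step 8
Reactants: 14 methyl (2S,3S)-4-(benzyloxy)-3-[3,5-bis(benzyloxy)phenyl]-2-{2,4-bis[(trifluoromethanesulfonyl)oxy]phenyl}-2,3-dihydro-1-benzofuran-6-carboxylate
Product: 15 4-[(2S,3S)-4-(benzyloxy)-3-[3,5-bis(benzyloxy)phenyl]-6-(hydroxymethyl)-2,3-dihydro-1-benzofuran-2-yl]-1,3-phenylene bis(trifluoromethanesulfonate)
Conditions: i-Bu2AlH (3 equiv), CH2Cl2, −78 °C; Rochelle salt work-up
Reagents that add atoms: none
Why: Hydride reduction of the aryl ester to the benzylic alcohol should leave aryl triflates, benzyl ethers and both stereocenters untouched at low temperature.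

Step 9
Reactants: 15 4-[(2S,3S)-4-(benzyloxy)-3-[3,5-bis(benzyloxy)phenyl]-6-(hydroxymethyl)-2,3-dihydro-1-benzofuran-2-yl]-1,3-phenylene bis(trifluoromethanesulfonate)
Product: 16 4-[(2S,3S)-4-(benzyloxy)-3-[3,5-bis(benzyloxy)phenyl]-6-formyl-2,3-dihydro-1-benzofuran-2-yl]-1,3-phenylene bis(trifluoromethanesulfonate)
Conditions: MnO2 (activated, excess), CH2Cl2, rt
Reagents that add atoms: none
Why: MnO2 oxidation is selective for the benzylic alcohol and is neutral, so the C2–O1 bond and the C3 stereocenter should be safe.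

Step 10
Reactants: 17 4-(benzyloxy)-3-methoxybenzyl alcohol
Product: 18 diethyl [4-(benzyloxy)-3-methoxybenzyl]phosphonate
Conditions: ZnI2 (1.5 equiv), P(OEt)3, toluene, reflux
Reagents that add atoms: triethyl phosphite, CCOP(OCC)OCC
Why: Lewis-acid-mediated Michaelis–Arbuzov phosphonylation of an electron-rich benzylic alcohol should give the phosphonate in one operation.

Step 11
Reactants: 16 4-[(2S,3S)-4-(benzyloxy)-3-[3,5-bis(benzyloxy)phenyl]-6-formyl-2,3-dihydro-1-benzofuran-2-yl]-1,3-phenylene bis(trifluoromethanesulfonate); 18 diethyl [4-(benzyloxy)-3-methoxybenzyl]phosphonate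
Product: 19 4-[(2S,3S)-4-(benzyloxy)-6-{(E)-2-[4-(benzyloxy)-3-methoxyphenyl]ethenyl}-3-[3,5-bis(benzyloxy)phenyl]-2,3-dihydro-1-benzofuran-2-yl]-1,3-phenylene bis(trifluoromethanesulfonate)
Conditions: NaH, THF, 0 °C (anion of 18 preformed, 1.3 equiv), then 16, 0 °C to rt
Reagents that add atoms: none
Why: Horner–Wadsworth–Emmons olefination should give the E-alkene, and the phosphonate anion is too weak a base to deprotonate C3–H, so no ring opening or epimerisation is expected.

Step 12
Reactants: 19 4-[(2S,3S)-4-(benzyloxy)-6-{(E)-2-[4-(benzyloxy)-3-methoxyphenyl]ethenyl}-3-[3,5-bis(benzyloxy)phenyl]-2,3-dihydro-1-benzofuran-2-yl]-1,3-phenylene bis(trifluoromethanesulfonate)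
Product: 20 4-[(2S,3S)-3-(3,5-dihydroxyphenyl)-4-hydroxy-6-[(E)-2-(4-hydroxy-3-methoxyphenyl)ethenyl]-2,3-dihydro-1-benzofuran-2-yl]-1,3-phenylene bis(trifluoromethanesulfonate)
Conditions: BCl3 (10 equiv), pentamethylbenzene (15 equiv), CH2Cl2, −78 °C
Reagents that add atoms: none
Why: Lewis-acid debenzylation with a non-basic cation scavenger should cleave the four aryl benzyl ethers without touching the stilbene or the methyl ether, and the ring B triflates keep the C2–O1 bond from ionising under the Lewis acid.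

Step 13
Reactants: 20 4-[(2S,3S)-3-(3,5-dihydroxyphenyl)-4-hydroxy-6-[(E)-2-(4-hydroxy-3-methoxyphenyl)ethenyl]-2,3-dihydro-1-benzofuran-2-yl]-1,3-phenylene bis(trifluoromethanesulfonate)
Product: 21 (2S,3S)-2-(2,4-dihydroxyphenyl)-3-(3,5-dihydroxyphenyl)-6-[(E)-2-(4-hydroxy-3-methoxyphenyl)ethenyl]-2,3-dihydro-1-benzofuran-4-ol
Conditions: Et4NOH (aq., 10 equiv), 1,4-dioxane, rt, argon; then aq. NH4Cl/AcOH to pH 5
Reagents that add atoms: none
Why: Hydroxide attack at sulfur (S–O cleavage of aryl triflates) should free the two ring B phenols; any reversible opening of C2–O1 through the para-phenoxide can only return the more stable trans ring, because C3 is not epimerisable.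

**Compound list**
1 | 2,4-dihydroxybenzaldehyde | O=Cc1ccc(O)cc1O | starting material
2 | 4-formyl-1,3-phenylene bis(trifluoromethanesulfonate) | O=Cc1ccc(OS(=O)(=O)C(F)(F)F)cc1OS(=O)(=O)C(F)(F)F | intermediate
3 | 3,5-bis(benzyloxy)benzyl bromide | BrCc1cc(OCc2ccccc2)cc(OCc2ccccc2)c1 | starting material
4 | diethyl [3,5-bis(benzyloxy)benzyl]phosphonate | CCOP(=O)(OCC)Cc1cc(OCc2ccccc2)cc(OCc2ccccc2)c1 | intermediate
5 | 4-{(E)-2-[3,5-bis(benzyloxy)phenyl]ethenyl}-1,3-phenylene bis(trifluoromethanesulfonate) | FC(F)(F)S(=O)(=O)Oc1ccc(/C=C/c2cc(OCc3ccccc3)cc(OCc3ccccc3)c2)c(OS(=O)(=O)C(F)(F)F)c1 | intermediate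
6 | 4-{(2R,3R)-3-[3,5-bis(benzyloxy)phenyl]oxiran-2-yl}-1,3-phenylene bis(trifluoromethanesulfonate) | FC(F)(F)S(=O)(=O)Oc1ccc([C@H]2O[C@@H]2c2cc(OCc3ccccc3)cc(OCc3ccccc3)c2)c(OS(=O)(=O)C(F)(F)F)c1 | intermediate
7 | methyl 4-bromo-3,5-dihydroxybenzoate | COC(=O)c1cc(O)c(Br)c(O)c1 | starting material
8 | methyl 3-(benzyloxy)-4-bromo-5-hydroxybenzoate | COC(=O)c1cc(O)c(Br)c(OCc2ccccc2)c1 | intermediate
9 | methyl 3-(benzyloxy)-4-bromo-5-[(trimethylsilyl)oxy]benzoate | COC(=O)c1cc(O[Si](C)(C)C)c(Br)c(OCc2ccccc2)c1 | intermediate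
10 | lithium 3-(benzyloxy)-5-(methoxycarbonyl)-2-(trimethylsilyl)phenolate | COC(=O)c1cc([O-])c([Si](C)(C)C)c(OCc2ccccc2)c1.[Li+] | intermediate
11 | methyl 3-(benzyloxy)-4-(trimethylsilyl)-5-{[(trifluoromethyl)sulfonyl]oxy}benzoate | COC(=O)c1cc(OCc2ccccc2)c([Si](C)(C)C)c(OS(=O)(=O)C(F)(F)F)c1 | intermediate
12 | methyl 3-(benzyloxy)-4,5-didehydrobenzoate (aryne) | COC(=O)C1=CC#CC(OCc2ccccc2)=C1 | intermediate
13 | zwitterion in which the oxirane oxygen of 6 is bonded to C7a of ring A and C3a carries the negative charge (O-aryl oxiranium) | COC(=O)c1cc(OCc2ccccc2)[c-]c(c1)[O+]1[C@H](c2ccc(OS(=O)(=O)C(F)(F)F)cc2OS(=O)(=O)C(F)(F)F)[C@H]1c1cc(OCc2ccccc2)cc(OCc2ccccc2)c1 | intermediate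
14 | methyl (2S,3S)-4-(benzyloxy)-3-[3,5-bis(benzyloxy)phenyl]-2-{2,4-bis[(trifluoromethanesulfonyl)oxy]phenyl}-2,3-dihydro-1-benzofuran-6-carboxylate | COC(=O)c1cc(OCc2ccccc2)c2c(c1)O[C@H](c1ccc(OS(=O)(=O)C(F)(F)F)cc1OS(=O)(=O)C(F)(F)F)[C@H]2c1cc(OCc2ccccc2)cc(OCc2ccccc2)c1 | intermediate
15 | 4-[(2S,3S)-4-(benzyloxy)-3-[3,5-bis(benzyloxy)phenyl]-6-(hydroxymethyl)-2,3-dihydro-1-benzofuran-2-yl]-1,3-phenylene bis(trifluoromethanesulfonate) | OCc1cc(OCc2ccccc2)c2c(c1)O[C@H](c1ccc(OS(=O)(=O)C(F)(F)F)cc1OS(=O)(=O)C(F)(F)F)[C@H]2c1cc(OCc2ccccc2)cc(OCc2ccccc2)c1 | intermediate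
16 | 4-[(2S,3S)-4-(benzyloxy)-3-[3,5-bis(benzyloxy)phenyl]-6-formyl-2,3-dihydro-1-benzofuran-2-yl]-1,3-phenylene bis(trifluoromethanesulfonate) | O=Cc1cc(OCc2ccccc2)c2c(c1)O[C@H](c1ccc(OS(=O)(=O)C(F)(F)F)cc1OS(=O)(=O)C(F)(F)F)[C@H]2c1cc(OCc2ccccc2)cc(OCc2ccccc2)c1 | intermediate
17 | 4-(benzyloxy)-3-methoxybenzyl alcohol | COc1cc(CO)ccc1OCc1ccccc1 | starting material
18 | diethyl [4-(benzyloxy)-3-methoxybenzyl]phosphonate | CCOP(=O)(OCC)Cc1ccc(OCc2ccccc2)c(OC)c1 | intermediate
19 | 4-[(2S,3S)-4-(benzyloxy)-6-{(E)-2-[4-(benzyloxy)-3-methoxyphenyl]ethenyl}-3-[3,5-bis(benzyloxy)phenyl]-2,3-dihydro-1-benzofuran-2-yl]-1,3-phenylene bis(trifluoromethanesulfonate) | COc1cc(/C=C/c2cc(OCc3ccccc3)c3c(c2)O[C@H](c2ccc(OS(=O)(=O)C(F)(F)F)cc2OS(=O)(=O)C(F)(F)F)[C@H]3c2cc(OCc3ccccc3)cc(OCc3ccccc3)c2)ccc1OCc1ccccc1 | intermediate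
20 | 4-[(2S,3S)-3-(3,5-dihydroxyphenyl)-4-hydroxy-6-[(E)-2-(4-hydroxy-3-methoxyphenyl)ethenyl]-2,3-dihydro-1-benzofuran-2-yl]-1,3-phenylene bis(trifluoromethanesulfonate) | COc1cc(/C=C/c2cc(O)c3c(c2)O[C@H](c2ccc(OS(=O)(=O)C(F)(F)F)cc2OS(=O)(=O)C(F)(F)F)[C@H]3c2cc(O)cc(O)c2)ccc1O | intermediate
21 | (2S,3S)-2-(2,4-dihydroxyphenyl)-3-(3,5-dihydroxyphenyl)-6-[(E)-2-(4-hydroxy-3-methoxyphenyl)ethenyl]-2,3-dihydro-1-benzofuran-4-ol | COc1cc(/C=C/c2cc(O)c3c(c2)O[C@H](c2ccc(O)cc2O)[C@H]3c2cc(O)cc(O)c2)ccc1O | target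

**Step count**
Total steps: 13. Longest linear sequence: 9 steps (steps 1, 3, 4, 7, 8, 9, 11, 12, 13).

**Steps most likely to fail, with fallbacks**

Step 7. The hindered, electron-poor oxirane oxygen may capture the aryne too slowly, so that the aryne is consumed by fluoride, solvent or itself. Bond rotation in the ion pair before collapse may also erode the trans selectivity; any cis isomer must be removed at this stage, while the triflates still lock C2. The fallback sets out from stilbene 5 and returns at 14, closing the same C3–C3a bond by known reductive coupling. Epoxidation of 5 with the enantiomeric Shi ketone should give 4-{(2S,3S)-3-[3,5-bis(benzyloxy)phenyl]oxiran-2-yl}-1,3-phenylene bis(trifluoromethanesulfonate) F1. Opening with TiCl4 (CH2Cl2, −78 °C) at the only ionisable carbon should give (1S)-2-[3,5-bis(benzyloxy)phenyl]-2-chloro-1-{2,4-bis[(trifluoromethanesulfonyl)oxy]phenyl}ethanol F2, as a mixture of epimers at the chlorine-bearing carbon. Mitsunobu etherification of F2 with phenol 8 (PPh3, diisopropyl azodicarboxylate, toluene, 0 °C) inverts the carbinol carbon and should give methyl 3-(benzyloxy)-4-bromo-5-{(1R)-2-[3,5-bis(benzyloxy)phenyl]-2-chloro-1-{2,4-bis[(trifluoromethanesulfonyl)oxy]phenyl}ethoxy}benzoate F3. Intramolecular nickel-catalysed reductive cross-electrophile coupling of F3 (NiBr2·MeOCH2CH2OMe, 4,4'-di-tert-butyl-2,2'-bipyridine, Mn powder, DMA, rt) then joins the aryl bromide to the secondary benzylic chloride. Bipyridine-ligated nickel should select the aryl bromide over the aryl triflates, and the planar C3 radical should be captured trans to the ring B aryl, so both chlorine epimers converge on 14.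

Step 6. The organolithium may add to the methyl ester in competition with bromine–lithium exchange. The fallback sets out from 8 and returns at 15, carrying C6 at the alcohol oxidation level through the aryne step. Reduction of 8 with i-Bu2AlH should give 3-(benzyloxy)-4-bromo-5-(hydroxymethyl)phenol F4. Bis-silylation with (Me3Si)2NH, n-BuLi (retro-Brook), PhNTf2 and mild methanolysis of the alkyl silyl ether should give 3-(benzyloxy)-5-(hydroxymethyl)-2-(trimethylsilyl)phenyl trifluoromethanesulfonate F5. TBSCl/imidazole then gives 3-(benzyloxy)-5-{[(tert-butyldimethylsilyl)oxy]methyl}-2-(trimethylsilyl)phenyl trifluoromethanesulfonate F6. The aryne insertion of step 7 with 6 would give 4-[(2S,3S)-4-(benzyloxy)-3-[3,5-bis(benzyloxy)phenyl]-6-{[(tert-butyldimethylsilyl)oxy]methyl}-2,3-dihydro-1-benzofuran-2-yl]-1,3-phenylene bis(trifluoromethanesulfonate) F7, and HF·pyridine (THF, 0 °C) frees alcohol 15.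

Step 4. Oxygen transfer to the electron-poor, ortho-substituted stilbene may be slow, with hydrolysis of the aryl triflates at pH 10.5 and oxidative decay of the ketone catalyst competing. The fallback sets out from aldehyde 2 and bromide 3 and returns at 6, replacing olefination and epoxidation by an asymmetric sulfur-ylide epoxidation (Johnson–Corey–Chaykovsky type with a C2-symmetric sulfide). Alkylation of (2S,5S)-2,5-dimethylthiolane with 3 should give (2S,5S)-1-[3,5-bis(benzyloxy)benzyl]-2,5-dimethylthiolan-1-ium bromide F8. Its ylide (LiN(SiMe3)2, THF, −78 °C) should add to 2 and close to the trans-oxirane 6 under anhydrous conditions that spare the triflates. The antipode of the sulfide is used if the sense of induction requires it.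

**Further compounds**
F1 | step 7 | 4-{(2S,3S)-3-[3,5-bis(benzyloxy)phenyl]oxiran-2-yl}-1,3-phenylene bis(trifluoromethanesulfonate) | FC(F)(F)S(=O)(=O)Oc1ccc([C@@H]2O[C@H]2c2cc(OCc3ccccc3)cc(OCc3ccccc3)c2)c(OS(=O)(=O)C(F)(F)F)c1
F2 | step 7 | (1S)-2-[3,5-bis(benzyloxy)phenyl]-2-chloro-1-{2,4-bis[(trifluoromethanesulfonyl)oxy]phenyl}ethanol (both epimers at the chlorine-bearing carbon) | O[C@@H](c1ccc(OS(=O)(=O)C(F)(F)F)cc1OS(=O)(=O)C(F)(F)F)C(Cl)c1cc(OCc2ccccc2)cc(OCc2ccccc2)c1
F3 | step 7 | methyl 3-(benzyloxy)-4-bromo-5-{(1R)-2-[3,5-bis(benzyloxy)phenyl]-2-chloro-1-{2,4-bis[(trifluoromethanesulfonyl)oxy]phenyl}ethoxy}benzoate | COC(=O)c1cc(OCc2ccccc2)c(Br)c(c1)O[C@H](c1ccc(OS(=O)(=O)C(F)(F)F)cc1OS(=O)(=O)C(F)(F)F)C(Cl)c1cc(OCc2ccccc2)cc(OCc2ccccc2)c1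
F4 | step 6 | 3-(benzyloxy)-4-bromo-5-(hydroxymethyl)phenol | OCc1cc(O)c(Br)c(OCc2ccccc2)c1
F5 | step 6 | 3-(benzyloxy)-5-(hydroxymethyl)-2-(trimethylsilyl)phenyl trifluoromethanesulfonate | OCc1cc(OCc2ccccc2)c([Si](C)(C)C)c(OS(=O)(=O)C(F)(F)F)c1
F6 | step 6 | 3-(benzyloxy)-5-{[(tert-butyldimethylsilyl)oxy]methyl}-2-(trimethylsilyl)phenyl trifluoromethanesulfonate | CC(C)(C)[Si](C)(C)OCc1cc(OCc2ccccc2)c([Si](C)(C)C)c(OS(=O)(=O)C(F)(F)F)c1
F7 | step 6 | 4-[(2S,3S)-4-(benzyloxy)-3-[3,5-bis(benzyloxy)phenyl]-6-{[(tert-butyldimethylsilyl)oxy]methyl}-2,3-dihydro-1-benzofuran-2-yl]-1,3-phenylene bis(trifluoromethanesulfonate) | CC(C)(C)[Si](C)(C)OCc1cc(OCc2ccccc2)c2c(c1)O[C@H](c1ccc(OS(=O)(=O)C(F)(F)F)cc1OS(=O)(=O)C(F)(F)F)[C@H]2c1cc(OCc2ccccc2)cc(OCc2ccccc2)c1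
F8 | step 4 | (2S,5S)-1-[3,5-bis(benzyloxy)benzyl]-2,5-dimethylthiolan-1-ium bromide | C[C@H]1CC[C@H](C)[S+]1Cc1cc(OCc2ccccc2)cc(OCc2ccccc2)c1.[Br-]
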